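**Assumptions (one line each)**
- The SMILES has a 28-carbon acyl chain (octacosanoate, C(=O) plus 27 carbons), and tyrosol supplies the alcohol part.
- The target has no stereocentres, so "single enantiomer" is trivially met and no stereochemical control is needed.

## Retrosynthetic overview
1. Disconnect the ester at the acyl C–C bond rather than the acyl C–O bond. Bongardol comes from a Pd-catalysed linear hydroesterification of 1-heptacosene with CO and tyrosol, so no octacosanoic acid or activated acyl species is ever used.
2. Disconnect 1-heptacosene by Cu-catalysed sp3–sp3 Kumada coupling of pent-4-enylmagnesium bromide with 1-bromodocosane.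
3. No rings are formed. The C22 and C5 fragments are joined first, then CO is inserted to make the C28 ester.

## Route

**Step 1**
Reactants: 1 (5-bromopent-1-ene)
Product: 2 (pent-4-en-1-ylmagnesium bromide, made in situ)
Conditions: Mg turnings (1.6 equiv), I2 (cat.), THF, 25–40 °C, 2 h
Reagents that add atoms: Mg, [Mg]
Why: Standard Grignard formation. The 4-pentenyl radical or anion does not cyclise appreciably (unlike 5-hexenyl), so the terminal alkene survives.

**Step 2**
Reactants: 2 (pent-4-en-1-ylmagnesium bromide, 1.6 equiv) and 3 (1-bromodocosane)
Product: 4 (1-heptacosene)
Conditions: Li2CuCl4 (5 mol%), THF/NMP, 0 °C to 40 °C, 12 h, then aq. NH4Cl work-up and silica plug (hexane)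
Reagents that add atoms: none (Li2CuCl4 is a catalyst, and the Grignard 2 is a listed reactant)
Why: Kochi–Schlosser Cu-catalysed coupling of an alkyl Grignard with a primary alkyl bromide forms the C22–C5 bond and leaves the terminal alkene untouched. Excess Grignard drives full consumption of the bromide, so no 1-docosene or residual bromide carries through. The volatile 1,9-decadiene homodimer is removed under vacuum. No stereocentre is formed.

**Step 3**
Reactants: 4 (1-heptacosene) and 5 (tyrosol, 2-(4-hydroxyphenyl)ethanol, 1.5 equiv)
Product: 6 (bongardol, 4-hydroxyphenethyl octacosanoate)
Conditions: Pd(OAc)2 (1 mol%), 1,2-bis(di-tert-butylphosphinomethyl)benzene (4 mol%), MsOH (10 mol%), CO (30 bar), toluene/anisole, 90 °C, 24 h; chromatography then recrystallisation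
Reagents that add atoms: carbon monoxide, [C-]#[O+]
Why: Pd–hydride hydroesterification (alkoxycarbonylation) with a bulky diphosphine gives the linear n-acyl product, and any internal isomers formed by chain-walking also funnel to the linear ester. The primary alcohol of tyrosol is far more nucleophilic toward the acyl–Pd species than the phenol, so the alkyl ester forms selectively. The product has no stereocentre.

**Final checks**
- **Structure:** Step 3 gives an ArCH2CH2–O–C(=O)–(CH2)26–CH3 ester with a free para-phenol, which matches the target. The acyl chain is 1 (C=O) + 2 (from the alkene) + 3 (from the pentenyl CH2's) + 22 (from the bromodocosane) = 28 carbons.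
- **Atom balance:**
  - Step 1: C5H9Br + Mg → C5H9MgBr.
  - Step 2: C5H9MgBr + C22H45Br → C27H54 + MgBr2.
  - Step 3: C27H54 + CO + C8H10O2 → C36H64O3, which is bongardol.
- **Functional groups:**
  - The alkene is untouched by the Grignard and Cu conditions.
  - The free phenol is not touched in steps 1–2, because tyrosol is only introduced in step 3.
  - In step 3 the phenol remains as the free OH, with its lower nucleophilicity as the main selectivity risk.
- **Stereochemistry:** There are no stereocentres to set or scramble.

## Compound list
1 | 5-bromopent-1-ene | C=CCCCBr | starting material
2 | pent-4-en-1-ylmagnesium bromide | C=CCCC[Mg]Br | intermediate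
3 | 1-bromodocosane | CCCCCCCCCCCCCCCCCCCCCCBr | starting material
4 | 1-heptacosene | C=CCCCCCCCCCCCCCCCCCCCCCCCCC | intermediate
5 | tyrosol | OCCc1ccc(O)cc1 | starting material
6 | bongardol (4-hydroxyphenethyl octacosanoate) | CCCCCCCCCCCCCCCCCCCCCCCCCCCC(=O)OCCc1ccc(O)cc1 | target (achiral)

## Totals
Total steps: 3. Longest linear sequence: 3 (steps 1 and 2 can be run in one pot).

## Three steps most likely to fail
1. **Step 3 (hydroesterification).** The risks are phenol acylation, acid-mediated hydroarylation of the alkene by the phenol, and poor solubility of the C27 alkene.
   - Fallback: run Pd/dtbpx methoxycarbonylation with MeOH to give methyl octacosanoate, then transesterify with tyrosol using a lipase such as Novozym 435 in toluene at 70 °C. This changes the approach to carbonylation followed by enzymatic acyl transfer.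
2. **Step 2 (Kumada coupling).** The C22 bromide is poorly soluble in THF and can undergo elimination to 1-docosene, which would be inseparable from the product.
   - Fallback: build an internal C27 alkene by Grubbs-II cross-metathesis of 1-octadecene with 1-undecene. The isomerising Pd step accepts internal alkenes and still gives the linear ester, although the statistical metathesis mixture needs separation.
3. **Step 1 (Grignard formation).** Wurtz homocoupling to 1,9-decadiene can consume the reagent.
   - Fallback: invert the polarity. Make docosylmagnesium bromide from 3 in warm THF and couple it with 5-bromopent-1-ene (or its tosylate) under the same Li2CuCl4 conditions.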